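## Retrosynthetic overview

1. Numbering (daucane): C1 = quaternary ring-fusion carbon carrying CH3-15; C2, C3 = the two CH2 of the five-membered ring; C4 = carbinol carbon; C5 = ring-fusion CH; C6 = acyloxy carbon; C7; C8 = formyl-bearing carbon (CHO = C14); C9 = vinylic CH; C10.
2. Endgame: the aryl ester at O6 comes last, after the C8(CHO)=C9 unit is made from a C9 ketone (aminomethylenation at C8, 1,2-reduction, dehydration). Before that, C6-OH comes from hydroxyl-directed reduction of a C6 ketone, the trans ring fusion from epimerisation of C5 next to that ketone, and C4-OH from convex-face hydration of a C3=C4 alkene.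
3. Key disconnection: the five-membered ring is cut at C2–C3 and C4–C5, a formal (3+2) cycloaddition of cyclopropyl ketone 8 with 3-methylbut-1-yne under SmI2 radical-relay catalysis.
4. Enabling feature: the C6 oxygen sits on the carbon next to C5, and C2 is a lone CH2 on quaternary C1. Written as a C6 ketone, the C5–C1–C2 three-membered ring fused to the seven-membered ring is a cyclopropyl ketone; its exocyclic C5–C2 bond is cleaved by the ketyl, freeing C2 as a radical for the C2–C3 bond and making C5 the enolate that closes C4–C5. The cyclopropane is a temporary ring that also fixes C1.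
5. Ring order: six-membered ketal ketone 1 → seven-membered enone (one-carbon ring enlargement) → temporary cyclopropane (Corey–Bakshi–Shibata reduction, hydroxyl-directed Simmons–Smith) → five-membered ring (key step).

Key step: step 7

Remark: bicyclic compounds are named with the daucane numbering above ("14-nordaucane" = daucane without C14); the beta face is the face of CH3-15; compounds 1, 9 and 18 are taken as commercial.

## Route

Step 1
Reactants: 1 7-methyl-1,4-dioxaspiro[4.5]decan-8-one (racemic)
Product: 2 7-methyl-8-(trimethylsilyloxy)-1,4-dioxaspiro[4.5]dec-7-ene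
Conditions: TMSCl, Et3N, DMF, 80 °C
Reagents that add atoms: chlorotrimethylsilane, C[Si](C)(C)Cl
Why: silyl enol ether formation under equilibrating conditions should give mainly the more substituted, tetrasubstituted enol ether, which erases the stereocentre of 1 and puts the methyl group on the carbon that becomes C1.

Step 2
Reactants: 2 7-methyl-8-(trimethylsilyloxy)-1,4-dioxaspiro[4.5]dec-7-ene
Product: 3 1-methyl-6-(trimethylsilyloxy)bicyclo[4.1.0]heptan-3-one ethylene ketal (racemic)
Conditions: Et2Zn, CH2I2, CH2Cl2, 0 °C to rt
Reagents that add atoms: diiodomethane, ICI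
Why: Simmons–Smith cyclopropanation (Furukawa reagent) of an electron-rich silyl enol ether is fast and gives the siloxycyclopropane, whose two stereocentres are of no consequence because both are destroyed in step 3.

Step 3
Reactants: 3 1-methyl-6-(trimethylsilyloxy)bicyclo[4.1.0]heptan-3-one ethylene ketal
Product: 5 10-methyl-1,4-dioxaspiro[4.6]undec-9-en-8-one, via beta-chloro ketone 4 (not isolated)
Conditions: FeCl3, DMF, 0 °C to rt; then NaOAc, MeOH, reflux
Reagents that add atoms: none
Why: Ito–Saegusa ring enlargement, in which one-electron oxidation of the siloxycyclopropane by FeCl3 (tamed by DMF, which should spare the dioxolane) cleaves the ring-fusion bond to the ring-expanded tertiary beta-keto radical, chlorine transfer from FeCl3 gives 4, and acetate-induced loss of HCl delivers the 3-methylcyclohept-2-enone 5.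

Step 4
Reactants: 5 10-methyl-1,4-dioxaspiro[4.6]undec-9-en-8-one
Product: 6 (8S)-10-methyl-1,4-dioxaspiro[4.6]undec-9-en-8-ol
Conditions: (R)-Me-CBS oxazaborolidine (C18H20BNO, 10 mol%), catecholborane, toluene, −78 °C
Reagents that add atoms: none
Why: Corey–Bakshi–Shibata reduction, in which the alkene side of the enone acts as the large group so that the (R)-catalyst should deliver hydride 1,2 to the face that gives the (S)-allylic alcohol; this step sets the absolute configuration of the whole route.

Step 5
Reactants: 6 (8S)-10-methyl-1,4-dioxaspiro[4.6]undec-9-en-8-ol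
Product: 7 (1R,2S,7R)-2-hydroxy-7-methylbicyclo[5.1.0]octan-5-one ethylene ketal
Conditions: Et2Zn, CH2I2, CH2Cl2, −10 °C to rt
Reagents that add atoms: diiodomethane, ICI
Why: hydroxyl-directed Simmons–Smith cyclopropanation, in which the zinc alkoxide delivers CH2 to the alkene face syn to OH (the normal outcome for cyclohept-2-enols), which sets the quaternary C1 and C5 with C2 on the face that the target requires.

Step 6
Reactants: 7 (1R,2S,7R)-2-hydroxy-7-methylbicyclo[5.1.0]octan-5-one ethylene ketal
Product: 8 (1R,7R)-7-methylbicyclo[5.1.0]octane-2,5-dione 5-(ethylene ketal)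
Conditions: (n-Pr)4N[RuO4] (5 mol%), NMO, 4 Å MS, CH2Cl2, rt
Reagents that add atoms: none
Why: Ley–Griffith oxidation of the secondary cyclopropyl carbinol under neutral conditions gives the cyclopropyl ketone without touching the ketal or the two cyclopropane stereocentres.

Step 7
Reactants: 8 (1R,7R)-7-methylbicyclo[5.1.0]octane-2,5-dione 5-(ethylene ketal); 9 3-methylbut-1-yne
Product: 10 (1R,5S)-9,9-(ethylenedioxy)-14-nordauc-3-en-6-one (cis-fused)
Conditions: SmI2 (20 mol%), Sm powder (20 mol%), THF, 55 °C, sealed tube, 9 in excess
Reagents that add atoms: none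
Why: SmI2 transfers one electron to the C6 ketone, the ketyl fragments the exocyclic C5–C2 cyclopropane bond to a trivalent-samarium enolate (C5=C6) and a primary radical at C2, this radical adds to the terminal alkyne carbon (new C2–C3 bond), the C4 vinyl radical adds back to the enolate carbon C5 (new C4–C5 bond), and the resulting ketyl returns its electron so that divalent samarium is regenerated. The closest known reaction type is the SmI2-catalysed formal (3+2) cycloaddition of alkyl cyclopropyl ketones, bicyclic ones included, with alkynes, run with substoichiometric Sm metal to keep the catalyst alive. The five-membered ring is closed by a 5-exo-trig attack of the vinyl radical on C5, and the seven-membered ring is untouched. C1 is not involved and keeps its configuration; the new stereocentre C5 is fixed by the tether, because C2 sits on one face of C1 and C4 can only reach the same face of C5, so the ring fusion is cis (H-5 cis to CH3-15). The step needs cleavage of C5–C2 and not of the ring-fusion bond C5–C1, which the overlap of the exocyclic bond with the ketyl in the bicyclo[5.1.0]octan-2-one should secure, and it needs radical attack at the unsubstituted alkyne carbon, which the terminal alkyne secures; the volatile alkyne is used in excess because the hindered primary radical adds slowly.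

Step 8
Reactants: 10 (1R,5S)-9,9-(ethylenedioxy)-14-nordauc-3-en-6-one
Product: 11 (1R,4R,5S)-9,9-(ethylenedioxy)-4-hydroxy-14-nordaucan-6-one (cis-fused)
Conditions: Co(acac)2 (20 mol%), PhSiH3, O2 (1 atm), THF, rt
Reagents that add atoms: dioxygen, O=O
Why: Mukaiyama hydration by hydrogen-atom transfer, in which H adds to C3 and the tertiary C4 radical is captured by O2 from the convex face of the cis-fused bicycle (the face of CH3-15 and H-5, away from the seven-membered ring) and reduced in situ, so the new C4-OH is cis to CH3-15 and the isopropyl group is pushed to the concave face.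

Step 9
Reactants: 11 (1R,4R,5S)-9,9-(ethylenedioxy)-4-hydroxy-14-nordaucan-6-one
Product: 12 (1R,4R,5R)-9,9-(ethylenedioxy)-4-hydroxy-14-nordaucan-6-one (trans-fused)
Conditions: DBU, toluene, 40 °C
Reagents that add atoms: none
Why: base-mediated epimerisation alpha to the C6 ketone under thermodynamic control, in which inversion at C5 moves the seven-membered ring away from the concave isopropyl group and allows the O4–H···O=C6 hydrogen bond, so the trans-fused ketol should be the sink; it has to follow step 8, because only the cis-fused bicycle offers a convex face for the C4 oxygen.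

Step 10
Reactants: 12 (1R,4R,5R)-9,9-(ethylenedioxy)-4-hydroxy-14-nordaucan-6-one
Product: 14 (1R,4R,5S,6S)-4,6-dihydroxy-14-nordaucan-9-one, via diol ketal 13 (not isolated)
Conditions: Me4NBH(OAc)3, MeCN/AcOH, −25 °C; then 2 M HCl, THF, rt
Reagents that add atoms: water, O
Why: Evans–Saksena reduction, in which boron bound to O4 delivers hydride intramolecularly to the face of the C6 carbonyl that carries C4, giving the 6-alcohol with oxygen cis to H-5 (an external hydride would attack the opposite face); aqueous acid then destroys the hydride and hydrolyses the dioxolane to the C9 ketone.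

Step 11
Reactants: 14 (1R,4R,5S,6S)-4,6-dihydroxy-14-nordaucan-9-one
Product: 15 (1R,4R,5S,6S,8E)-14-(dimethylamino)-4,6-dihydroxydauc-8(14)-en-9-one
Conditions: t-BuOCH(NMe2)2, toluene, 90 °C
Reagents that add atoms: tert-butoxybis(dimethylamino)methane (Bredereck's reagent), CN(C)C(OC(C)(C)C)N(C)C
Why: aminomethylenation with Bredereck's reagent occurs at C8, the unhindered alpha-methylene of the C9 ketone (C10 is neopentylic), gives the (E)-enaminone and brings in C14, while any hydroxyl that has exchanged with the reagent is returned on aqueous work-up.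

Step 12
Reactants: 15 (1R,4R,5S,6S,8E)-14-(dimethylamino)-4,6-dihydroxydauc-8(14)-en-9-one
Product: 17 (1R,4R,5S,6S)-4,6-dihydroxydauc-8-en-14-al, via amino allylic alcohol 16 (not isolated)
Conditions: LiAlH4, THF, −20 to 0 °C; then 1 M HCl, THF, 0 °C
Reagents that add atoms: water, O
Why: 1,2-reduction of the vinylogous amide followed by acid, in which the C9 hydroxyl leaves through the enamine as a vinylogous iminium ion that water hydrolyses to the transposed enal C8(CHO)=C9 (1,3-carbonyl transposition); transannular attack of O6 on C9 is not expected, because it would force CH3-15 into the endo position over the C7–C8 bridge.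

Step 13
Reactants: 17 (1R,4R,5S,6S)-4,6-dihydroxydauc-8-en-14-al; 18 4-(tert-butyldimethylsilyloxy)benzoic acid
Product: 19 (1R,4R,5S,6S)-4-hydroxy-14-oxodauc-8-en-6-yl 4-(tert-butyldimethylsilyloxy)benzoate
Conditions: EDC·HCl, DMAP, CH2Cl2, rt
Reagents that add atoms: none
Why: Steglich esterification acylates only the secondary 6-OH, since the tertiary 4-OH is inert to the acylpyridinium intermediate and the enal is not affected.

Step 14
Reactants: 19 (1R,4R,5S,6S)-4-hydroxy-14-oxodauc-8-en-6-yl 4-(tert-butyldimethylsilyloxy)benzoate
Product: 20 (1R,4R,5S,6S)-4-hydroxy-14-oxodauc-8-en-6-yl 4-hydroxybenzoate (target)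
Conditions: HF·pyridine, THF, 0 °C
Reagents that add atoms: none
Why: fluoride-mediated cleavage of the aryl silyl ether is fast and leaves the benzoate, the enal and the tertiary alcohol untouched.

## Compound list

1 | 7-methyl-1,4-dioxaspiro[4.5]decan-8-one (racemic) | CC1CC2(CCC1=O)OCCO2 | starting material
2 | 7-methyl-8-(trimethylsilyloxy)-1,4-dioxaspiro[4.5]dec-7-ene | CC1=C(O[Si](C)(C)C)CCC2(C1)OCCO2 | intermediate
3 | 1-methyl-6-(trimethylsilyloxy)bicyclo[4.1.0]heptan-3-one ethylene ketal (racemic) | CC12CC3(OCCO3)CCC1(O[Si](C)(C)C)C2 | intermediate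
4 | 10-chloro-10-methyl-1,4-dioxaspiro[4.6]undecan-8-one (racemic) | CC1(Cl)CC(=O)CCC2(C1)OCCO2 | intermediate
5 | 10-methyl-1,4-dioxaspiro[4.6]undec-9-en-8-one | CC1=CC(=O)CCC2(C1)OCCO2 | intermediate
6 | (8S)-10-methyl-1,4-dioxaspiro[4.6]undec-9-en-8-ol | CC1=C[C@@H](O)CCC2(C1)OCCO2 | intermediate
7 | (1R,2S,7R)-2-hydroxy-7-methylbicyclo[5.1.0]octan-5-one ethylene ketal (cyclopropane CH2 cis to OH) | C[C@]12C[C@H]1[C@@H](O)CCC3(C2)OCCO3 | intermediate
8 | (1R,7R)-7-methylbicyclo[5.1.0]octane-2,5-dione 5-(ethylene ketal) | C[C@]12C[C@H]1C(=O)CCC3(C2)OCCO3 | intermediate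
9 | 3-methylbut-1-yne | CC(C)C#C | starting material
10 | (1R,5S)-9,9-(ethylenedioxy)-14-nordauc-3-en-6-one (cis-fused, H-5 cis to CH3-15) | CC(C)C1=CC[C@]2(C)CC3(CCC(=O)[C@H]12)OCCO3 | intermediate
11 | (1R,4R,5S)-9,9-(ethylenedioxy)-4-hydroxy-14-nordaucan-6-one (cis-fused, 4-OH cis to CH3-15) | CC(C)[C@]1(O)CC[C@]2(C)CC3(CCC(=O)[C@H]12)OCCO3 | intermediate
12 | (1R,4R,5R)-9,9-(ethylenedioxy)-4-hydroxy-14-nordaucan-6-one (trans-fused) | CC(C)[C@]1(O)CC[C@]2(C)CC3(CCC(=O)[C@H]21)OCCO3 | intermediate
13 | (1R,4R,5S,6S)-9,9-(ethylenedioxy)-14-nordaucane-4,6-diol | CC(C)[C@]1(O)CC[C@]2(C)CC3(CC[C@H](O)[C@H]21)OCCO3 | intermediate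
14 | (1R,4R,5S,6S)-4,6-dihydroxy-14-nordaucan-9-one | CC(C)[C@]1(O)CC[C@]2(C)CC(=O)CC[C@H](O)[C@H]21 | intermediate
15 | (1R,4R,5S,6S,8E)-14-(dimethylamino)-4,6-dihydroxydauc-8(14)-en-9-one | CC(C)[C@]1(O)CC[C@]2(C)CC(=O)/C(=C/N(C)C)C[C@H](O)[C@H]21 | intermediate
16 | (1R,4R,5S,6S,8E)-14-(dimethylamino)dauc-8(14)-ene-4,6,9-triol (C9 epimers) | CC(C)[C@]1(O)CC[C@]2(C)CC(O)/C(=C/N(C)C)C[C@H](O)[C@H]21 | intermediate
17 | (1R,4R,5S,6S)-4,6-dihydroxydauc-8-en-14-al | CC(C)[C@]1(O)CC[C@]2(C)CC=C(C=O)C[C@H](O)[C@H]21 | intermediate
18 | 4-(tert-butyldimethylsilyloxy)benzoic acid | CC(C)(C)[Si](C)(C)Oc1ccc(cc1)C(=O)O | starting material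
19 | (1R,4R,5S,6S)-4-hydroxy-14-oxodauc-8-en-6-yl 4-(tert-butyldimethylsilyloxy)benzoate | CC(C)[C@]1(O)CC[C@]2(C)CC=C(C=O)C[C@H](OC(=O)c3ccc(O[Si](C)(C)C(C)(C)C)cc3)[C@H]21 | intermediate
20 | (1R,4R,5S,6S)-4-hydroxy-14-oxodauc-8-en-6-yl 4-hydroxybenzoate | CC(C)[C@]1(O)CC[C@]2(C)CC=C(C=O)C[C@H](OC(=O)c3ccc(O)cc3)[C@H]21 | target

## Step count and risks

Total step count: 14. Longest linear sequence: 14 steps (1 to 20).

Steps most likely to fail:

Step 7. What may go wrong: the hindered primary C2 radical may add too slowly to an unactivated alkyne, so that hydrogen abstraction from the solvent or decay of the divalent samarium catalyst outruns the relay. Opening of the ring-fusion bond C5–C1 in place of C5–C2 is the second concern. Fallback: it sets out from 8 and comes back to the route at 11.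
- Under the same SmI2/Sm conditions 8 is combined with methyl 2-isopropylacrylate (methyl 3-methyl-2-methylidenebutanoate, a known electron-poor alkene). It should capture the nucleophilic C2 radical much faster, and the ester-stabilised tertiary radical then closes onto C5. This gives the cis-fused keto ester 4-(methoxycarbonyl)-9,9-(ethylenedioxy)-14-nordaucan-6-one F1 as a mixture of C4 epimers, with the C2–C3 and C4–C5 bonds in place.
- LiI in refluxing ethyl acetate demethylates the hindered ester to the acid F2.
- DCC and N-hydroxypyridine-2-thione convert it into the Barton ester F3.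
- Irradiation under O2 with t-BuSH decarboxylates F3; the planar C4 radical should take up O2 from the convex face to give the hydroperoxide F4, which P(OMe)3 reduces to 11.
- Both C4 epimers of F1 converge, because the configuration of C4 is decided only when the radical is trapped.

Step 9. What may go wrong: dehydration of the tertiary ketol to the conjugated C4=C5 enone, or retro-aldol opening of the five-membered ring, may compete with the slow enolisation at the hindered C5; the equilibrium may also stop short of full conversion. Fallback: it sets out from 11 and comes back at 12, and it changes the controlling element from a free ketol under a Brønsted base to a metal template.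
- The ketol is equilibrated as its magnesium chelate (MgBr2·OEt2, i-Pr2NEt, CH2Cl2, soft enolisation).
- Only the trans-fused isomer, in which O4 and the C6 carbonyl are cis on the five-membered ring, can close the six-membered O4–Mg–O6 chelate, so the chelate becomes the sink.
- The metal-bound O4 is a far poorer leaving group, which suppresses the dehydration.
- The fallback passes through no compound outside the list (F0).

Step 8. What may go wrong: face selectivity in the capture of the small O2 molecule by the C4 radical may be poor, or cobalt hydride may move the C3=C4 bond into conjugation with the C6 ketone. Fallback: it sets out from 10 and comes back at 11.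
- m-CPBA (NaHCO3, CH2Cl2, 0 °C) epoxidises the C3=C4 bond in a concerted way from the convex face to give the epoxy ketone F5.
- LiAlH4 (THF, 0 °C) opens the epoxide at the less substituted C3 and reduces the C6 ketone as well, giving the diol F6 (C6 epimers, of no consequence).
- (n-Pr)4N[RuO4]/NMO reoxidises the secondary alcohol to the ketol 11.

Further compounds
F1 | step 7 | 4-(methoxycarbonyl)-9,9-(ethylenedioxy)-14-nordaucan-6-one (1R,5S, cis-fused, C4 epimers) | COC(=O)C1(C(C)C)CC[C@]2(C)CC3(CCC(=O)[C@H]12)OCCO3
F2 | step 7 | 9,9-(ethylenedioxy)-6-oxo-14-nordaucane-4-carboxylic acid (1R,5S, cis-fused, C4 epimers) | OC(=O)C1(C(C)C)CC[C@]2(C)CC3(CCC(=O)[C@H]12)OCCO3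
F3 | step 7 | 2-thioxopyridin-1(2H)-yl ester of F2 (Barton ester) | CC(C)C1(C(=O)ON4C=CC=CC4=S)CC[C@]2(C)CC3(CCC(=O)[C@H]12)OCCO3
F4 | step 7 | (1R,4R,5S)-9,9-(ethylenedioxy)-4-hydroperoxy-14-nordaucan-6-one (cis-fused) | CC(C)[C@]1(OO)CC[C@]2(C)CC3(CCC(=O)[C@H]12)OCCO3
F5 | step 8 | 3,4-epoxy-9,9-(ethylenedioxy)-14-nordaucan-6-one (cis-fused, epoxide cis to CH3-15) | CC(C)[C@@]12O[C@H]2C[C@]3(C)CC4(CCC(=O)[C@H]13)OCCO4
F6 | step 8 | (1R,4R,5R)-9,9-(ethylenedioxy)-14-nordaucane-4,6-diol (cis-fused, C6 epimers) | CC(C)[C@]1(O)CC[C@]2(C)CC3(CCC(O)[C@H]12)OCCO3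
F0 | step 9 | none | none
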